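The readings come from a simulation on assumed constants, noise included.

In this closed flask substrate, target and isomer of the product together keep the charge: Saturday's last reading sums to 99.4%. So I need two things, how much substrate remains and how the loss divides.

all flasks: gas phase 95 mM (held)
- Saturday's: substrate 0.40 M; the very flask that is asked about, followed so far
- Monday's: substrate 0.27 M; run made earlier
- flask: substrate 0.40 M; time 2.5 h

| run | time / min | isomer of the product / % | target / % | substrate / % |
|---|---|---|---|---|
| Saturday's | 2.50 | 0.3 | 0.7 | 99.4 |
| Saturday's | 8.00 | 1.6 | 4.6 | 94.4 |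
| Saturday's | 15.0 | 2.8 | 11.1 | 85.4 |
| Saturday's | 20.0 | 5.6 | 15.3 | 80.3 |
| Saturday's | 30.0 | 10.9 | 20.5 | 68.0 |
| Monday's | 12.0 | 2.2 | 9.3 | 88.3 |
| Monday's | 25.0 | 9.7 | 20.5 | 69.7 |
| Monday's | 40.0 | 17.7 | 30.6 | 51.7 |
| Monday's | 50.0 | 23.8 | 34.9 | 40.7 |
| Monday's | 60.0 | 27.8 | 40.2 | 32.0 |

(each reading ± 0.5 percentage points)

- the species that holds most of what was charged as substrate, at 2.5 h (isomer of the product / substrate / target)
- the largest share itself, whichever of these holds it, in percent of the substrate charged

- at the start none of the gas phase is in solution

From 25.0 min to 60.0 min, Monday's run gains 0.480 of isomer per part of substrate lost; this is the late isomer share, a selectivity. Its zero is the even split, 0.5, where target merely keeps its lead, 9.6 percentage points at Saturday's last reading. Below the even split, that lead grows. Saturday's flask reads 0.466 from 15.0 min to 30.0 min, but up to 15.0 min its share reads lower, 0.192, so I start from the last reading. One number is not enough, since it says nothing of the substrate left. Monday's substrate falls by a fraction 0.0222 min⁻¹; held steady, this leaves 4.71% in Saturday's flask at 2.5 h. I expect target 53.4% and isomer 41.3%.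

The forecast gives target at 54%, judging that “the isomer looks parallel to target rather than formed from it”. The flask gives target at 53.7%, with isomer 42.7% and substrate 3.60%.

    gas phase ⇌ dissolved gas, rate k1*(csat - [dissolved gas]) (kL = 0.100 min⁻¹)
    substrate + dissolved gas → target (k = 0.350 M⁻¹ min⁻¹)
    dissolved gas → decomposition product (k = 4.70 × 10⁻⁵ min⁻¹)
    target ⇌ isomer of the product (K = 0.810, k = 0.0680 min⁻¹)

Read at 1.5 h, the same flask is the further case. From Saturday's last reading, Monday's fraction, held steady, gives an estimate of 17.9% of substrate, and the share 0.480 divides the loss into target 46.5% and isomer 35.0%. That flask holds substrate 20%, isomer 34.2% and target 46.0%.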